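## Retrosynthetic overview

1. Target 44 ⇐ acid-labile global deprotection of quinone 43 ⇐ para-oxidation of 2-amido-1-naphthol 42 ⇐ amide bond between dienoic acid 25 and aminonaphthol 40.
2. Acid 25 ⇐ Z-selective Still–Gennari olefination ⇐ cross-metathesis enal ⇐ crotylboration of C7 aldehyde 20 (sets C6, C7).
3. Key C–C bond C10–C11: titanium syn-aldol union of Roche-derived ethyl ketone 4 (C7–C10) with aldehyde 11 (C11–C17, from an Evans aldol), then 1,3-anti reduction (C9).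
4. Aminonaphthol 40 ⇐ Curtius rearrangement at C2 of a 1-hydroxy-2-naphthoate ⇐ Michael–Dieckmann annulation of methyl acrylate onto an isophthalate made from atraric acid.
5. Ring order: tetrahydrofuran ring, then dioxane ring of the bicyclic ketal (one acid step, early); carbocyclic ring A of the naphthalene (annulation, then aromatisation); quinone oxidation level last.

Assumptions: chain positions C1–C17 run from the amide carbonyl to the ketal methyl; naphthalene positions in the Why lines use the quinone numbering (N on C2, carboxyl on C5). The tartrate crotylboronate and the trifluoroethyl phosphonate are treated as stock reagents made by standard procedures.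

## Route

Step 1
Reactants: 1 methyl (R)-3-hydroxy-2-methylpropanoate
Product: 2 methyl (R)-3-(benzyloxy)-2-methylpropanoate
Conditions: BnOC(=NH)CCl3, TfOH (cat.), CH2Cl2/cyclohexane, 0 °C → rt
Reagents that add atoms: benzyl 2,2,2-trichloroacetimidate, ClC(Cl)(Cl)C(=N)OCc1ccccc1
Why: Acid-catalysed imidate benzylation needs no base, so the Roche stereocentre (future C8) is not epimerised.

Step 2
Reactants: 2 benzyl-protected Roche ester
Product: 3 (R)-3-(benzyloxy)-N-methoxy-N,2-dimethylpropanamide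
Conditions: MeNH(OMe)·HCl, i-PrMgCl, THF, −20 °C
Reagents that add atoms: N,O-dimethylhydroxylamine hydrochloride, CNOC.Cl
Why: Weinreb amidation with the magnesium amide converts the ester without enolising the α-stereocentre.

Step 3
Reactants: 3 Weinreb amide
Product: 4 (R)-1-(benzyloxy)-2-methylpentan-3-one
Conditions: EtMgBr, THF, 0 °C
Reagents that add atoms: ethylmagnesium bromide, CC[Mg]Br
Why: Grignard addition to a Weinreb amide stops at the ketone because of the stable magnesium chelate.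

Step 4
Reactants: 5 (R)-4-benzyl-3-propanoyl-1,3-oxazolidin-2-one, 6 pent-4-enal
Product: 8 (R)-4-benzyl-3-[(2R,3S)-3-hydroxy-2-methylhept-6-enoyl]-1,3-oxazolidin-2-one, via Z-dibutylboron enolate 7 (not isolated)
Conditions: Bu2BOTf, i-Pr2NEt, CH2Cl2, −78 → 0 °C; 6, −78 → 0 °C; H2O2, MeOH/pH 7 buffer
Reagents that add atoms: none
Why: Evans syn-aldol reaction; the Z-boron enolate reacts through a Zimmerman–Traxler chair on the face away from the auxiliary benzyl group and sets C12 (R) and C13 (S) as the syn pair.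

Step 5
Reactants: 8 Evans aldol adduct
Product: 9 (R)-4-benzyl-3-[(2R,3S)-3-[(tert-butyldimethylsilyl)oxy]-2-methylhept-6-enoyl]-1,3-oxazolidin-2-one
Conditions: TBSOTf, 2,6-lutidine, CH2Cl2, −78 → 0 °C
Reagents that add atoms: tert-butyldimethylsilyl trifluoromethanesulfonate, CC(C)(C)[Si](C)(C)OS(=O)(=O)C(F)(F)F
Why: Silyl triflate with a hindered base silylates the secondary alcohol without retro-aldol cleavage.

Step 6
Reactants: 9 silylated imide
Product: 10 (2S,3S)-3-[(tert-butyldimethylsilyl)oxy]-2-methylhept-6-en-1-ol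
Conditions: LiBH4, MeOH (1 equiv), THF, 0 °C
Reagents that add atoms: none
Why: Reductive cleavage of the Evans auxiliary gives the primary alcohol; the descriptor at C12 changes by priority only.

Step 7
Reactants: 10 primary alcohol
Product: 11 (2R,3S)-3-[(tert-butyldimethylsilyl)oxy]-2-methylhept-6-enal
Conditions: Dess–Martin periodinane, NaHCO3, CH2Cl2, 0 °C → rt
Reagents that add atoms: none
Why: Buffered Dess–Martin oxidation gives the α-methyl aldehyde without epimerising C12; it is used crude.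

Step 8
Reactants: 4 Roche-derived ethyl ketone, 11 C11–C17 aldehyde
Product: 13 (2R,4S,5R,6S,7S)-1-(benzyloxy)-7-[(tert-butyldimethylsilyl)oxy]-5-hydroxy-2,4,6-trimethylundec-10-en-3-one, via chlorotitanium Z-enolate 12 (not isolated)
Conditions: TiCl4, i-Pr2NEt, CH2Cl2, −78 °C; then 11, −78 °C
Reagents that add atoms: none
Why: Titanium-mediated syn-aldol addition, the key fragment union forming C10–C11. The chelated Z-enolate reacts through a chair transition state to give the 8,10-syn/10,11-syn adduct under control of C8, and this is the anti-Felkin face of 11 that Z-enolates prefer, so both partners reinforce.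

Step 9
Reactants: 13 β-hydroxy ketone
Product: 14 (2R,3R,4R,5S,6S,7S)-1-(benzyloxy)-7-[(tert-butyldimethylsilyl)oxy]-2,4,6-trimethylundec-10-ene-3,5-diol
Conditions: Me4NBH(OAc)3, MeCN/AcOH, −30 °C
Reagents that add atoms: none
Why: Evans–Saksena reduction; intramolecular hydride delivery from the C11 alkoxyborohydride gives the 9,11-anti diol and sets C9.

Step 10
Reactants: 14 anti-diol alkene
Product: 15 (5S,6S,7S,8R,9R,10R)-11-(benzyloxy)-5-[(tert-butyldimethylsilyl)oxy]-7,9-dihydroxy-6,8,10-trimethylundecan-2-one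
Conditions: PdCl2 (10 mol%), CuCl, O2 (1 atm), DMF/H2O (7:1), rt
Reagents that add atoms: water, O
Why: Tsuji–Wacker oxidation converts the terminal alkene with Markovnikov selectivity into the C16 methyl ketone.

Step 11
Reactants: 15 silyloxy methyl ketone
Product: 17 (2R,3R,4R)-1-(benzyloxy)-4-[(1S,3S,4R,5S)-1,4-dimethyl-2,8-dioxabicyclo[3.2.1]octan-3-yl]-2-methylpentan-3-ol, via triol ketone 16 (not isolated)
Conditions: HF (48% aq)/MeCN, 0 °C → rt
Reagents that add atoms: none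
Why: Acidic desilylation frees the C13 hydroxyl, which forms the five-membered hemiketal before the C11 hydroxyl closes the dioxane ring (thermodynamic intramolecular ketalisation). The C16 configuration is dictated by the bridged ring, and the C9 hydroxyl cannot reach.

Step 12
Reactants: 17 bicyclic ketal alcohol
Product: 18 {[(2R,3R,4S)-1-(benzyloxy)-4-[(1S,3R,4R,5S)-1,4-dimethyl-2,8-dioxabicyclo[3.2.1]octan-3-yl]-2-methylpentan-3-yl]oxy}triethylsilane
Conditions: TESOTf, 2,6-lutidine, CH2Cl2, −78 °C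
Reagents that add atoms: triethylsilyl trifluoromethanesulfonate, CC[Si](CC)(CC)OS(=O)(=O)C(F)(F)F
Why: Low-temperature silylation of the hindered C9 alcohol; the ketal is inert under these buffered conditions (descriptor changes are priority changes only).

Step 13
Reactants: 18 benzyl ether
Product: 19 (2R,3R,4S)-4-[(1S,3R,4R,5S)-1,4-dimethyl-2,8-dioxabicyclo[3.2.1]octan-3-yl]-2-methyl-3-[(triethylsilyl)oxy]pentan-1-ol
Conditions: H2 (1 atm), Pd/C, EtOAc, rt
Reagents that add atoms: none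
Why: Hydrogenolysis of the benzyl ether; no alkene is present, and the silyl ether and ketal are stable in ethyl acetate.

Step 14
Reactants: 19 primary alcohol
Product: 20 (2S,3S,4S)-4-[(1S,3R,4R,5S)-1,4-dimethyl-2,8-dioxabicyclo[3.2.1]octan-3-yl]-2-methyl-3-[(triethylsilyl)oxy]pentanal
Conditions: Dess–Martin periodinane, NaHCO3, CH2Cl2, 0 °C → rt
Reagents that add atoms: none
Why: Buffered Dess–Martin oxidation to the epimerisable C7 aldehyde, which is used at once.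

Step 15
Reactants: 20 C7 aldehyde
Product: 21 (3S,4S,5R,6R,7S)-7-[(1S,3R,4R,5S)-1,4-dimethyl-2,8-dioxabicyclo[3.2.1]octan-3-yl]-3,5-dimethyl-6-[(triethylsilyl)oxy]oct-1-en-4-ol
Conditions: (R,R)-diisopropyl tartrate (E)-crotylboronate, 4 Å MS, toluene, −78 °C; aq. NaHCO3
Reagents that add atoms: diisopropyl (4R,5R)-2-[(E)-but-2-en-1-yl]-1,3,2-dioxaborolane-4,5-dicarboxylate, C/C=C/CB1O[C@@H](C(=O)OC(C)C)[C@@H](O1)C(=O)OC(C)C
Why: Roush crotylboration through a closed chair transition state; the E-boronate gives the 6,7-anti pair, and the (R,R)-reagent attacks the Si face, which is also the Felkin face of 20 (matched), giving 7,8-syn.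

Step 16
Reactants: 21 homoallylic alcohol
Product: 22 (3S,4S,5R,6S,7S)-7-[(1S,3R,4R,5S)-1,4-dimethyl-2,8-dioxabicyclo[3.2.1]octan-3-yl]-3,5-dimethyl-4,6-bis[(triethylsilyl)oxy]oct-1-ene
Conditions: TESOTf, 2,6-lutidine, CH2Cl2, −78 → 0 °C
Reagents that add atoms: triethylsilyl trifluoromethanesulfonate, CC[Si](CC)(CC)OS(=O)(=O)C(F)(F)F
Why: Silyl triflate protection of the hindered C7 alcohol, so both carbinols are carried as acid-labile ethers.

Step 17
Reactants: 22 terminal alkene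
Product: 23 (2E,4S,5S,6R,7S,8S)-8-[(1S,3R,4R,5S)-1,4-dimethyl-2,8-dioxabicyclo[3.2.1]octan-3-yl]-4,6-dimethyl-5,7-bis[(triethylsilyl)oxy]non-2-enal
Conditions: (E)-crotonaldehyde (10 equiv), second-generation Hoveyda–Grubbs catalyst (5 mol%), CH2Cl2, 40 °C
Reagents that add atoms: (E)-but-2-enal, C/C=C/C=O
Why: Olefin cross-metathesis with excess crotonaldehyde gives the E-enal (C4=C5) under thermodynamic control and releases propene.

Step 18
Reactants: 23 E-enal
Product: 24 methyl (2Z,4E,6S,7S,8R,9S,10S)-10-[(1S,3R,4R,5S)-1,4-dimethyl-2,8-dioxabicyclo[3.2.1]octan-3-yl]-2,6,8-trimethyl-7,9-bis[(triethylsilyl)oxy]undeca-2,4-dienoate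
Conditions: (CF3CH2O)2P(O)CH(Me)CO2Me, KN(SiMe3)2, 18-crown-6, THF, −78 °C
Reagents that add atoms: methyl 2-[bis(2,2,2-trifluoroethoxy)phosphoryl]propanoate, COC(=O)C(C)P(=O)(OCC(F)(F)F)OCC(F)(F)F
Why: Still–Gennari olefination; the trifluoroethyl phosphonate with a dissociated potassium counter-ion gives the Z-trisubstituted C2=C3 bond under kinetic control.

Step 19
Reactants: 24 dienoate
Product: 25 (2Z,4E,6S,7S,8R,9S,10S)-10-[(1S,3R,4R,5S)-1,4-dimethyl-2,8-dioxabicyclo[3.2.1]octan-3-yl]-2,6,8-trimethyl-7,9-bis[(triethylsilyl)oxy]undeca-2,4-dienoic acid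
Conditions: LiOH·H2O, THF/MeOH/H2O (3:1:1), rt; 1 M HCl to pH 4, 0 °C
Reagents that add atoms: lithium hydroxide, [Li+].[OH-]
Why: Saponification of the methyl ester; the hindered triethylsilyl ethers and the ketal tolerate hydroxide at room temperature.

Step 20
Reactants: 26 methyl 2,4-dihydroxy-3,6-dimethylbenzoate (atraric acid)
Product: 27 methyl 5-formyl-2,4-dihydroxy-3,6-dimethylbenzoate
Conditions: Cl2CHOMe, TiCl4, CH2Cl2, 0 °C; aq. HCl
Reagents that add atoms: dichloromethyl methyl ether, COC(Cl)Cl; water, O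
Why: Rieche formylation; electrophilic substitution can only occur at the single free ring position, ortho to a hydroxyl.

Step 21
Reactants: 27 formyl diphenol
Product: 28 methyl 5-formyl-2,4-bis(methoxymethoxy)-3,6-dimethylbenzoate
Conditions: NaH, MOMCl, DMF, 0 °C → rt
Reagents that add atoms: chloromethyl methyl ether, COCCl
Why: Williamson-type alkylation of both chelated phenoxides installs acetal ethers that survive strong base and fall off in the final acid step.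

Step 22
Reactants: 28 aldehyde
Product: 29 3-(methoxycarbonyl)-4,6-bis(methoxymethoxy)-2,5-dimethylbenzoic acid
Conditions: NaClO2, NaH2PO4, 2-methyl-2-butene, t-BuOH/H2O, rt
Reagents that add atoms: sodium chlorite, [Na+].[O-]Cl=O
Why: Pinnick oxidation of the hindered aryl aldehyde with hypochlorite scavenging; the ring has no free position to chlorinate.

Step 23
Reactants: 29 acid
Product: 30 1-tert-butyl 3-methyl 4,6-bis(methoxymethoxy)-2,5-dimethylbenzene-1,3-dicarboxylate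
Conditions: Me2NCH(Ot-Bu)2, toluene, 80 °C
Reagents that add atoms: N,N-dimethylformamide di-tert-butyl acetal, CN(C)C(OC(C)(C)C)OC(C)(C)C
Why: O-alkylation of the carboxylate by a tert-butyl cation donor is insensitive to the two ortho substituents and gives the diester with two ester groups of different reactivity on an otherwise symmetric ring.

Step 24
Reactants: 30 mixed diester, 31 methyl acrylate
Product: 33 5-tert-butyl 2-methyl 1-hydroxy-6,8-bis(methoxymethoxy)-7-methyl-3,4-dihydronaphthalene-2,5-dicarboxylate, via Michael adduct 32 (not isolated)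
Conditions: LiN(i-Pr)2 (2.2 equiv), THF, −78 °C; 31, −78 → 0 °C; AcOH
Reagents that add atoms: none
Why: Staunton–Weinreb type Michael–Dieckmann annulation; lateral lithiation of the methyl group flanked by both esters, conjugate addition, and Dieckmann closure onto the methyl ester (far more electrophilic than the tert-butyl ester) build ring A. Because the ring is symmetric, either closure gives the same skeleton.

Step 25
Reactants: 33 cyclic β-keto ester (enol form)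
Product: 34 5-tert-butyl 2-methyl 1-hydroxy-6,8-bis(methoxymethoxy)-7-methylnaphthalene-2,5-dicarboxylate
Conditions: DDQ, toluene, 80 °C
Reagents that add atoms: none
Why: DDQ dehydrogenation of the β-keto ester is driven by aromatisation to the 1-naphthol.

Step 26
Reactants: 34 naphthol
Product: 35 5-tert-butyl 2-methyl 1-(benzyloxy)-6,8-bis(methoxymethoxy)-7-methylnaphthalene-2,5-dicarboxylate
Conditions: BnBr, K2CO3, DMF, 60 °C
Reagents that add atoms: benzyl bromide, BrCc1ccccc1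
Why: Williamson benzylation masks the C1 hydroxyl so the later isocyanate cannot cyclise onto it.

Step 27
Reactants: 35 benzyl ether diester
Product: 36 1-(benzyloxy)-5-(tert-butoxycarbonyl)-6,8-bis(methoxymethoxy)-7-methylnaphthalene-2-carboxylic acid
Conditions: LiOH·H2O, THF/MeOH/H2O, 50 °C; 1 M HCl to pH 4, 0 °C
Reagents that add atoms: lithium hydroxide, [Li+].[OH-]
Why: Selective saponification; the methyl ester is cleaved while the doubly ortho-substituted tert-butyl ester resists hydroxide.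

Step 28
Reactants: 36 naphthoic acid
Product: 39 tert-butyl 5-(benzyloxy)-6-{[(benzyloxy)carbonyl]amino}-2,4-bis(methoxymethoxy)-3-methylnaphthalene-1-carboxylate, via acyl azide 37 (not isolated), via isocyanate 38 (not isolated)
Conditions: (PhO)2P(O)N3, Et3N, toluene, rt → 90 °C; then BnOH, 90 °C
Reagents that add atoms: diphenylphosphoryl azide, [N-]=[N+]=NP(=O)(Oc1ccccc1)Oc1ccccc1; benzyl alcohol, OCc1ccccc1
Why: Curtius rearrangement places nitrogen on C2, and benzyl alcohol traps the isocyanate as the Cbz carbamate.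

Step 29
Reactants: 39 Cbz carbamate benzyl ether
Product: 40 tert-butyl 6-amino-5-hydroxy-2,4-bis(methoxymethoxy)-3-methylnaphthalene-1-carboxylate
Conditions: H2 (1 atm), Pd/C, EtOAc/THF, rt, degassed; filtered under argon
Reagents that add atoms: none
Why: One neutral hydrogenolysis removes the O-benzyl and Cbz groups, giving the air-sensitive aminonaphthol for immediate use.

Step 30
Reactants: 25 dienoic acid, 40 aminonaphthol
Product: 42 tert-butyl 6-{[(2Z,4E,6S,7S,8R,9S,10S)-10-[(1S,3R,4R,5S)-1,4-dimethyl-2,8-dioxabicyclo[3.2.1]octan-3-yl]-2,6,8-trimethyl-7,9-bis[(triethylsilyl)oxy]undeca-2,4-dienoyl]amino}-5-hydroxy-2,4-bis(methoxymethoxy)-3-methylnaphthalene-1-carboxylate, via acid chloride 41 (not isolated)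
Conditions: 25, Me2C=C(Cl)NMe2, CH2Cl2, 0 °C; then 40, pyridine, −20 → 0 °C, argon
Reagents that add atoms: none
Why: Neutral acid chloride formation with the Ghosez reagent, then N-acylation of the electron-rich arylamine, which outpaces O-acylation of the hydrogen-bonded naphthol and leaves the 2Z geometry intact.

Step 31
Reactants: 42 amido naphthol
Product: 43 tert-butyl 6-{[(2Z,4E,6S,7S,8R,9S,10S)-10-[(1S,3R,4R,5S)-1,4-dimethyl-2,8-dioxabicyclo[3.2.1]octan-3-yl]-2,6,8-trimethyl-7,9-bis[(triethylsilyl)oxy]undeca-2,4-dienoyl]amino}-2,4-bis(methoxymethoxy)-3-methyl-5,8-dioxo-5,8-dihydronaphthalene-1-carboxylate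
Conditions: (KSO3)2NO (2.5 equiv), KH2PO4 buffer (pH 6.5), acetone/H2O, 0 °C → rt
Reagents that add atoms: potassium nitrosodisulfonate, [K+].[K+].[O-]S(=O)(=O)N([O])S(=O)(=O)[O-]
Why: Teuber oxidation; the nitroxyl radical oxidises the 1-naphthol at its free para position C4 to the 1,4-naphthoquinone without touching the diene, silyl ethers or acetals.

Step 32
Reactants: 43 protected quinone
Product: 44 rifsaliniketal, 6-{[(2Z,4E,6S,7S,8R,9R,10R)-10-[(1S,3S,4R,5S)-1,4-dimethyl-2,8-dioxabicyclo[3.2.1]octan-3-yl]-7,9-dihydroxy-2,6,8-trimethylundeca-2,4-dienoyl]amino}-2,4-dihydroxy-3-methyl-5,8-dioxo-5,8-dihydronaphthalene-1-carboxylic acid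
Conditions: CF3CO2H/H2O/CH2Cl2 (5:1:5), 0 °C → rt; reversed-phase purification
Reagents that add atoms: none
Why: Acidolysis removes both methoxymethyl ethers, the tert-butyl ester and both triethylsilyl ethers in one step; the bicyclic ketal is the thermodynamic form and survives.

## Compound list

1 | methyl (R)-3-hydroxy-2-methylpropanoate | COC(=O)[C@H](C)CO | starting material
2 | methyl (R)-3-(benzyloxy)-2-methylpropanoate | COC(=O)[C@H](C)COCc1ccccc1 | intermediate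
3 | (R)-3-(benzyloxy)-N-methoxy-N,2-dimethylpropanamide | CON(C)C(=O)[C@H](C)COCc1ccccc1 | intermediate
4 | (R)-1-(benzyloxy)-2-methylpentan-3-one | CCC(=O)[C@H](C)COCc1ccccc1 | intermediate
5 | (R)-4-benzyl-3-propanoyl-1,3-oxazolidin-2-one | CCC(=O)N1[C@H](Cc2ccccc2)COC1=O | starting material
6 | pent-4-enal | C=CCCC=O | starting material
7 | Z-dibutylboron enolate of 5 (formed in situ) | C/C=C(\OB(CCCC)CCCC)N1[C@H](Cc2ccccc2)COC1=O | intermediate
8 | (R)-4-benzyl-3-[(2R,3S)-3-hydroxy-2-methylhept-6-enoyl]-1,3-oxazolidin-2-one | C=CCC[C@H](O)[C@@H](C)C(=O)N1[C@H](Cc2ccccc2)COC1=O | intermediate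
9 | (R)-4-benzyl-3-[(2R,3S)-3-[(tert-butyldimethylsilyl)oxy]-2-methylhept-6-enoyl]-1,3-oxazolidin-2-one | C=CCC[C@H](O[Si](C)(C)C(C)(C)C)[C@@H](C)C(=O)N1[C@H](Cc2ccccc2)COC1=O | intermediate
10 | (2S,3S)-3-[(tert-butyldimethylsilyl)oxy]-2-methylhept-6-en-1-ol | C=CCC[C@H](O[Si](C)(C)C(C)(C)C)[C@@H](C)CO | intermediate
11 | (2R,3S)-3-[(tert-butyldimethylsilyl)oxy]-2-methylhept-6-enal | C=CCC[C@H](O[Si](C)(C)C(C)(C)C)[C@@H](C)C=O | intermediate
12 | chlorotitanium Z-enolate of 4 (formed in situ) | C/C=C(\O[Ti](Cl)(Cl)Cl)[C@H](C)COCc1ccccc1 | intermediate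
13 | (2R,4S,5R,6S,7S)-1-(benzyloxy)-7-[(tert-butyldimethylsilyl)oxy]-5-hydroxy-2,4,6-trimethylundec-10-en-3-one | c1ccccc1COC[C@@H](C)C(=O)[C@@H](C)[C@H](O)[C@H](C)[C@H](CCC=C)O[Si](C)(C)C(C)(C)C | intermediate
14 | (2R,3R,4R,5S,6S,7S)-1-(benzyloxy)-7-[(tert-butyldimethylsilyl)oxy]-2,4,6-trimethylundec-10-ene-3,5-diol | c1ccccc1COC[C@@H](C)[C@@H](O)[C@@H](C)[C@H](O)[C@H](C)[C@H](CCC=C)O[Si](C)(C)C(C)(C)C | intermediate
15 | (5S,6S,7S,8R,9R,10R)-11-(benzyloxy)-5-[(tert-butyldimethylsilyl)oxy]-7,9-dihydroxy-6,8,10-trimethylundecan-2-one | c1ccccc1COC[C@@H](C)[C@@H](O)[C@@H](C)[C@H](O)[C@H](C)[C@H](CCC(C)=O)O[Si](C)(C)C(C)(C)C | intermediate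
16 | (5S,6R,7R,8R,9R,10R)-11-(benzyloxy)-5,7,9-trihydroxy-6,8,10-trimethylundecan-2-one (formed in situ) | c1ccccc1COC[C@@H](C)[C@@H](O)[C@@H](C)[C@H](O)[C@H](C)[C@@H](O)CCC(C)=O | intermediate
17 | (2R,3R,4R)-1-(benzyloxy)-4-[(1S,3S,4R,5S)-1,4-dimethyl-2,8-dioxabicyclo[3.2.1]octan-3-yl]-2-methylpentan-3-ol | C(OC[C@@H](C)[C@@H](O)[C@@H](C)[C@@H]1O[C@@]2(C)CC[C@H](O2)[C@H]1C)c1ccccc1 | intermediate
18 | {[(2R,3R,4S)-1-(benzyloxy)-4-[(1S,3R,4R,5S)-1,4-dimethyl-2,8-dioxabicyclo[3.2.1]octan-3-yl]-2-methylpentan-3-yl]oxy}triethylsilane | C(OC[C@@H](C)[C@@H](O[Si](CC)(CC)CC)[C@@H](C)[C@@H]1O[C@@]2(C)CC[C@H](O2)[C@H]1C)c1ccccc1 | intermediate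
19 | (2R,3R,4S)-4-[(1S,3R,4R,5S)-1,4-dimethyl-2,8-dioxabicyclo[3.2.1]octan-3-yl]-2-methyl-3-[(triethylsilyl)oxy]pentan-1-ol | OC[C@@H](C)[C@@H](O[Si](CC)(CC)CC)[C@@H](C)[C@@H]1O[C@@]2(C)CC[C@H](O2)[C@H]1C | intermediate
20 | (2S,3S,4S)-4-[(1S,3R,4R,5S)-1,4-dimethyl-2,8-dioxabicyclo[3.2.1]octan-3-yl]-2-methyl-3-[(triethylsilyl)oxy]pentanal | O=C[C@@H](C)[C@@H](O[Si](CC)(CC)CC)[C@@H](C)[C@@H]1O[C@@]2(C)CC[C@H](O2)[C@H]1C | intermediate
21 | (3S,4S,5R,6R,7S)-7-[(1S,3R,4R,5S)-1,4-dimethyl-2,8-dioxabicyclo[3.2.1]octan-3-yl]-3,5-dimethyl-6-[(triethylsilyl)oxy]oct-1-en-4-ol | C=C[C@H](C)[C@H](O)[C@@H](C)[C@@H](O[Si](CC)(CC)CC)[C@@H](C)[C@@H]1O[C@@]2(C)CC[C@H](O2)[C@H]1C | intermediate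
22 | (3S,4S,5R,6S,7S)-7-[(1S,3R,4R,5S)-1,4-dimethyl-2,8-dioxabicyclo[3.2.1]octan-3-yl]-3,5-dimethyl-4,6-bis[(triethylsilyl)oxy]oct-1-ene | C=C[C@H](C)[C@H](O[Si](CC)(CC)CC)[C@@H](C)[C@@H](O[Si](CC)(CC)CC)[C@@H](C)[C@@H]1O[C@@]2(C)CC[C@H](O2)[C@H]1C | intermediate
23 | (2E,4S,5S,6R,7S,8S)-8-[(1S,3R,4R,5S)-1,4-dimethyl-2,8-dioxabicyclo[3.2.1]octan-3-yl]-4,6-dimethyl-5,7-bis[(triethylsilyl)oxy]non-2-enal | O=C/C=C/[C@H](C)[C@H](O[Si](CC)(CC)CC)[C@@H](C)[C@@H](O[Si](CC)(CC)CC)[C@@H](C)[C@@H]1O[C@@]2(C)CC[C@H](O2)[C@H]1C | intermediate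
24 | methyl (2Z,4E,6S,7S,8R,9S,10S)-10-[(1S,3R,4R,5S)-1,4-dimethyl-2,8-dioxabicyclo[3.2.1]octan-3-yl]-2,6,8-trimethyl-7,9-bis[(triethylsilyl)oxy]undeca-2,4-dienoate | C/C(=C/C=C/[C@H](C)[C@H](O[Si](CC)(CC)CC)[C@@H](C)[C@@H](O[Si](CC)(CC)CC)[C@@H](C)[C@@H]1O[C@@]2(C)CC[C@H](O2)[C@H]1C)C(=O)OC | intermediate
25 | (2Z,4E,6S,7S,8R,9S,10S)-10-[(1S,3R,4R,5S)-1,4-dimethyl-2,8-dioxabicyclo[3.2.1]octan-3-yl]-2,6,8-trimethyl-7,9-bis[(triethylsilyl)oxy]undeca-2,4-dienoic acid | C/C(=C/C=C/[C@H](C)[C@H](O[Si](CC)(CC)CC)[C@@H](C)[C@@H](O[Si](CC)(CC)CC)[C@@H](C)[C@@H]1O[C@@]2(C)CC[C@H](O2)[C@H]1C)C(=O)O | intermediate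
26 | methyl 2,4-dihydroxy-3,6-dimethylbenzoate (atraric acid) | COC(=O)c1c(C)cc(O)c(C)c1O | starting material
27 | methyl 5-formyl-2,4-dihydroxy-3,6-dimethylbenzoate | COC(=O)c1c(C)c(C=O)c(O)c(C)c1O | intermediate
28 | methyl 5-formyl-2,4-bis(methoxymethoxy)-3,6-dimethylbenzoate | COC(=O)c1c(C)c(C=O)c(OCOC)c(C)c1OCOC | intermediate
29 | 3-(methoxycarbonyl)-4,6-bis(methoxymethoxy)-2,5-dimethylbenzoic acid | COC(=O)c1c(C)c(C(=O)O)c(OCOC)c(C)c1OCOC | intermediate
30 | 1-tert-butyl 3-methyl 4,6-bis(methoxymethoxy)-2,5-dimethylbenzene-1,3-dicarboxylate | COC(=O)c1c(C)c(C(=O)OC(C)(C)C)c(OCOC)c(C)c1OCOC | intermediate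
31 | methyl acrylate | C=CC(=O)OC | starting material
32 | 1-tert-butyl 3-methyl 2-(4-methoxy-4-oxobutyl)-4,6-bis(methoxymethoxy)-5-methylbenzene-1,3-dicarboxylate (formed in situ as its lithium enolate) | COC(=O)CCCc1c(C(=O)OC)c(OCOC)c(C)c(OCOC)c1C(=O)OC(C)(C)C | intermediate
33 | 5-tert-butyl 2-methyl 1-hydroxy-6,8-bis(methoxymethoxy)-7-methyl-3,4-dihydronaphthalene-2,5-dicarboxylate | COC(=O)C1=C(O)c2c(OCOC)c(C)c(OCOC)c(C(=O)OC(C)(C)C)c2CC1 | intermediate
34 | 5-tert-butyl 2-methyl 1-hydroxy-6,8-bis(methoxymethoxy)-7-methylnaphthalene-2,5-dicarboxylate | COC(=O)c1ccc2c(C(=O)OC(C)(C)C)c(OCOC)c(C)c(OCOC)c2c1O | intermediate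
35 | 5-tert-butyl 2-methyl 1-(benzyloxy)-6,8-bis(methoxymethoxy)-7-methylnaphthalene-2,5-dicarboxylate | COC(=O)c1ccc2c(C(=O)OC(C)(C)C)c(OCOC)c(C)c(OCOC)c2c1OCc1ccccc1 | intermediate
36 | 1-(benzyloxy)-5-(tert-butoxycarbonyl)-6,8-bis(methoxymethoxy)-7-methylnaphthalene-2-carboxylic acid | OC(=O)c1ccc2c(C(=O)OC(C)(C)C)c(OCOC)c(C)c(OCOC)c2c1OCc1ccccc1 | intermediate
37 | acyl azide of 36 (formed in situ) | [N-]=[N+]=NC(=O)c1ccc2c(C(=O)OC(C)(C)C)c(OCOC)c(C)c(OCOC)c2c1OCc1ccccc1 | intermediate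
38 | tert-butyl 5-(benzyloxy)-6-isocyanato-2,4-bis(methoxymethoxy)-3-methylnaphthalene-1-carboxylate (formed in situ) | O=C=Nc1ccc2c(C(=O)OC(C)(C)C)c(OCOC)c(C)c(OCOC)c2c1OCc1ccccc1 | intermediate
39 | tert-butyl 5-(benzyloxy)-6-{[(benzyloxy)carbonyl]amino}-2,4-bis(methoxymethoxy)-3-methylnaphthalene-1-carboxylate | O=C(Nc1ccc2c(C(=O)OC(C)(C)C)c(OCOC)c(C)c(OCOC)c2c1OCc1ccccc1)OCc1ccccc1 | intermediate
40 | tert-butyl 6-amino-5-hydroxy-2,4-bis(methoxymethoxy)-3-methylnaphthalene-1-carboxylate | Nc1ccc2c(C(=O)OC(C)(C)C)c(OCOC)c(C)c(OCOC)c2c1O | intermediate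
41 | (2Z,4E,6S,7S,8R,9S,10S)-10-[(1S,3R,4R,5S)-1,4-dimethyl-2,8-dioxabicyclo[3.2.1]octan-3-yl]-2,6,8-trimethyl-7,9-bis[(triethylsilyl)oxy]undeca-2,4-dienoyl chloride (formed in situ) | C/C(=C/C=C/[C@H](C)[C@H](O[Si](CC)(CC)CC)[C@@H](C)[C@@H](O[Si](CC)(CC)CC)[C@@H](C)[C@@H]1O[C@@]2(C)CC[C@H](O2)[C@H]1C)C(Cl)=O | intermediate
42 | tert-butyl 6-{[(2Z,4E,6S,7S,8R,9S,10S)-10-[(1S,3R,4R,5S)-1,4-dimethyl-2,8-dioxabicyclo[3.2.1]octan-3-yl]-2,6,8-trimethyl-7,9-bis[(triethylsilyl)oxy]undeca-2,4-dienoyl]amino}-5-hydroxy-2,4-bis(methoxymethoxy)-3-methylnaphthalene-1-carboxylate | C/C(=C/C=C/[C@H](C)[C@H](O[Si](CC)(CC)CC)[C@@H](C)[C@@H](O[Si](CC)(CC)CC)[C@@H](C)[C@@H]1O[C@@]2(C)CC[C@H](O2)[C@H]1C)C(=O)Nc1ccc2c(C(=O)OC(C)(C)C)c(OCOC)c(C)c(OCOC)c2c1O | intermediate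
43 | tert-butyl 6-{[(2Z,4E,6S,7S,8R,9S,10S)-10-[(1S,3R,4R,5S)-1,4-dimethyl-2,8-dioxabicyclo[3.2.1]octan-3-yl]-2,6,8-trimethyl-7,9-bis[(triethylsilyl)oxy]undeca-2,4-dienoyl]amino}-2,4-bis(methoxymethoxy)-3-methyl-5,8-dioxo-5,8-dihydronaphthalene-1-carboxylate | C/C(=C/C=C/[C@H](C)[C@H](O[Si](CC)(CC)CC)[C@@H](C)[C@@H](O[Si](CC)(CC)CC)[C@@H](C)[C@@H]1O[C@@]2(C)CC[C@H](O2)[C@H]1C)C(=O)NC1=CC(=O)c2c(C(=O)OC(C)(C)C)c(OCOC)c(C)c(OCOC)c2C1=O | intermediate
44 | rifsaliniketal, 6-{[(2Z,4E,6S,7S,8R,9R,10R)-10-[(1S,3S,4R,5S)-1,4-dimethyl-2,8-dioxabicyclo[3.2.1]octan-3-yl]-7,9-dihydroxy-2,6,8-trimethylundeca-2,4-dienoyl]amino}-2,4-dihydroxy-3-methyl-5,8-dioxo-5,8-dihydronaphthalene-1-carboxylic acid | C/C(=C/C=C/[C@H](C)[C@H](O)[C@@H](C)[C@@H](O)[C@@H](C)[C@@H]1O[C@@]2(C)CC[C@H](O2)[C@H]1C)C(=O)NC1=CC(=O)c2c(C(=O)O)c(O)c(C)c(O)c2C1=O | target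

## Step count and risks

Total step count: 32. Longest linear sequence: 19 steps (5 + 6 → 44: steps 4–19, then 30–32).

Three steps most likely to fail:

Step 24 (Michael–Dieckmann annulation). The crowded benzylic anion may add poorly to methyl acrylate, or the adduct enolate may start acrylate oligomerisation. The fallback sets out from 30 and switches to a Hauser-type sulfoxide annulation. Lateral lithiation with LiN(i-Pr)2 and quenching with PhSSPh gives the sulfide 1-tert-butyl 3-methyl 4,6-bis(methoxymethoxy)-5-methyl-2-[(phenylsulfanyl)methyl]benzene-1,3-dicarboxylate F2. One equivalent of mCPBA at −40 °C gives the sulfoxide 1-tert-butyl 3-methyl 4,6-bis(methoxymethoxy)-5-methyl-2-[(phenylsulfinyl)methyl]benzene-1,3-dicarboxylate F3. Its more stabilised anion (LiN(i-Pr)2, THF, −78 °C) adds to 31 and closes onto the methyl ester to give 5-tert-butyl 2-methyl 1-hydroxy-6,8-bis(methoxymethoxy)-7-methyl-4-(phenylsulfinyl)-3,4-dihydronaphthalene-2,5-dicarboxylate F4, which is not isolated. Warming in toluene to 80 °C causes thermal syn-elimination of benzenesulfenic acid and aromatises it directly. The fallback comes back to the route at 34, so the DDQ step is not needed.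

Step 17 (cross-metathesis). The alkene in 22 carries an allylic methyl branch and a homoallylic silyl ether, and may react sluggishly or mainly homodimerise the crotonaldehyde. The fallback sets out from 22 and builds the enal by carbonyl olefination instead. Ozonolysis (O3, CH2Cl2/MeOH, −78 °C; PPh3) gives (2R,3R,4S,5S,6S)-6-[(1S,3R,4R,5S)-1,4-dimethyl-2,8-dioxabicyclo[3.2.1]octan-3-yl]-2,4-dimethyl-3,5-bis[(triethylsilyl)oxy]heptanal F1. A Wittig reaction with (triphenylphosphoranylidene)acetaldehyde in toluene at 80 °C re-installs C4 and adds C3 as the E-enal. The fallback comes back to the route at 23.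

Step 31 (late-stage Teuber oxidation). The radical oxidant must attack C4 next to the peri tert-butyl ester on a precious intermediate. The fallback sets out from 42 and uses an ionic two-electron oxidation with a small nucleophile. PhI(OAc)2 (2.2 equiv) in MeOH at 0 °C gives the quinone monoketal tert-butyl 6-{[(2Z,4E,6S,7S,8R,9S,10S)-10-[(1S,3R,4R,5S)-1,4-dimethyl-2,8-dioxabicyclo[3.2.1]octan-3-yl]-2,6,8-trimethyl-7,9-bis[(triethylsilyl)oxy]undeca-2,4-dienoyl]amino}-8,8-dimethoxy-2,4-bis(methoxymethoxy)-3-methyl-5-oxo-5,8-dihydronaphthalene-1-carboxylate F5. The aqueous CF3CO2H treatment of step 32 then hydrolyses the dimethyl ketal together with the protecting groups. The fallback comes back to the route at 44, bypassing 43.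

Further compounds

F1 | step 17 | (2R,3R,4S,5S,6S)-6-[(1S,3R,4R,5S)-1,4-dimethyl-2,8-dioxabicyclo[3.2.1]octan-3-yl]-2,4-dimethyl-3,5-bis[(triethylsilyl)oxy]heptanal | O=C[C@H](C)[C@H](O[Si](CC)(CC)CC)[C@@H](C)[C@@H](O[Si](CC)(CC)CC)[C@@H](C)[C@@H]1O[C@@]2(C)CC[C@H](O2)[C@H]1C
F2 | step 24 | 1-tert-butyl 3-methyl 4,6-bis(methoxymethoxy)-5-methyl-2-[(phenylsulfanyl)methyl]benzene-1,3-dicarboxylate | COC(=O)c1c(CSc2ccccc2)c(C(=O)OC(C)(C)C)c(OCOC)c(C)c1OCOC
F3 | step 24 | 1-tert-butyl 3-methyl 4,6-bis(methoxymethoxy)-5-methyl-2-[(phenylsulfinyl)methyl]benzene-1,3-dicarboxylate | COC(=O)c1c(CS(=O)c2ccccc2)c(C(=O)OC(C)(C)C)c(OCOC)c(C)c1OCOC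
F4 | step 24 | 5-tert-butyl 2-methyl 1-hydroxy-6,8-bis(methoxymethoxy)-7-methyl-4-(phenylsulfinyl)-3,4-dihydronaphthalene-2,5-dicarboxylate | COC(=O)C1=C(O)c2c(OCOC)c(C)c(OCOC)c(C(=O)OC(C)(C)C)c2C(S(=O)c3ccccc3)C1
F5 | step 31 | tert-butyl 6-{[(2Z,4E,6S,7S,8R,9S,10S)-10-[(1S,3R,4R,5S)-1,4-dimethyl-2,8-dioxabicyclo[3.2.1]octan-3-yl]-2,6,8-trimethyl-7,9-bis[(triethylsilyl)oxy]undeca-2,4-dienoyl]amino}-8,8-dimethoxy-2,4-bis(methoxymethoxy)-3-methyl-5-oxo-5,8-dihydronaphthalene-1-carboxylate | C/C(=C/C=C/[C@H](C)[C@H](O[Si](CC)(CC)CC)[C@@H](C)[C@@H](O[Si](CC)(CC)CC)[C@@H](C)[C@@H]1O[C@@]2(C)CC[C@H](O2)[C@H]1C)C(=O)NC1=CC(OC)(OC)c2c(C(=O)OC(C)(C)C)c(OCOC)c(C)c(OCOC)c2C1=O
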